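Late times came first for me: the flask is asked at 20 h, and the earlier runs stop at 15.0 h.

| setting | ash | cedar | birch | flask |
|---|---|---|---|---|
| substrate | 20 mM | 31 mM | 14 mM | 14 mM |
| reagent | 18.2 mM | 18.2 mM | 27 mM | 18.2 mM |
| remark | run made earlier | run made earlier | run made earlier |  |
| time |  |  |  | 20 h |

| run | time / h | side product A / % | target / % |
|---|---|---|---|
| ash | 0.833 | 37 | 39 |
| ash | 2.50 | 34 | 37 |
| ash | 5.00 | 34 | 38 |
| ash | 6.00 | 36 | 38 |
| ash | 10.0 | 35 | 38 |
| ash | 12.0 | 38 | 36 |
| ash | 15.0 | 39 | 35 |
| cedar | 0.833 | 29 | 32 |
| cedar | 2.50 | 31 | 33 |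
| cedar | 5.00 | 30 | 33 |
| cedar | 6.00 | 32 | 32 |
| cedar | 10.0 | 33 | 32 |
| cedar | 12.0 | 31 | 31 |
| cedar | 15.0 | 34 | 33 |
| birch | 3.00 | 53 | 39 |
| birch | 6.00 | 51 | 35 |
| birch | 10.0 | 53 | 33 |
| birch | 12.0 | 54 | 33 |
| birch | 15.0 | 54 | 34 |

(readings scatter by 1.5 percentage points)



- share of side product A in side product A plus target at 30 s
- share of side product A in side product A plus target at 20 h

I worked in fractions of the substrate charge and took the split, side product A over target, summed over the samples from 10.0 h on. Ash and cedar share a reagent charge but differ in substrate, and they gave 1.03 and 1.02, equal within the scatter, so I dropped the substrate charge from the rule. I pooled both runs into the reference split, a selectivity factor at 18.2 mM of reagent, 1.02. But birch, with more reagent, gave 1.61. In powers of ten its reagent charge stood 0.171 above the reference and its split 0.198, so I took the split as proportional to the reagent charge.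

The flask has the reference reagent charge, so its split is the reference split, and its share at 20 h is 50.6 %. No run was sampled before 0.833 h, far later than 30 s, so the readings do not show that early moment, and as a guess I carried the reference split back to it, which gave 50.6 % again.

The forecast stood at 49 % for 30 s, below mine, and at 56 % for 20 h, above mine, where it worked from the reagent-to-substrate ratio: “I interpolate”.

The flask gave 47.9 % and 49.9 %.

    substrate → target (k = 0.156 min⁻¹)
    substrate + target → side product B (k = 9.59 L mol⁻¹ min⁻¹)
    substrate + reagent → side product A (k = 8.85 L mol⁻¹ min⁻¹)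
    substrate + reagent ⇌ intermediate (K = 16.0 L mol⁻¹, k = 124 L mol⁻¹ min⁻¹)
    substrate ⇌ dormant form (K = 0.651, k = 0.269 min⁻¹)

In this flask substrate was down to 0 % by 2.00 h, with side product A and target at 40.5 % and 40.7 %, the amounts they still held at 20.0 h. A neighbour flask charged with 31 mM of reagent lies 0.231 above the reference in powers of ten, which lifted the reference split to 1.74 and gave me a share of 63.5 %. That neighbour flask stood at 62.9 %.

(Readings and results come from a simulation from invented constants, noise included.)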